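**Retrosynthetic overview**
- The enal is unmasked last (diethyl acetal and two aryl MOM ethers, one acid step); its three carbons come from a Suzuki–Miyaura coupling on an aryl bromide.
- The dioxane ring (O1, C2, C3, O4, C4a, C8a) is cut at O4–C3 (phenol oxygen to the aryl-bearing benzylic carbon) and at C2–C3; both bonds and both stereocentres are made in one amine-catalysed domino from lactol 7 and aldehyde 9, with hydride reduction in the same flask.
- Enabling feature: C2 (the CH2OH carbon) lies between O1 and benzylic C3, so with the exocyclic carbon as an aldehyde, C2=C3 is the alkene of an α-aryloxy enal; its β-carbon C3 is then in reach of the second catechol oxygen (O4 on C4a of ring B) for a six-membered closure.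
- Lactol 7 comes from 5-bromo-ortho-vanillin (O-alkylation of its single phenol fixes which oxygen carries C2, then Baeyer–Villiger oxidation and acetal hydrolysis); aldehyde 9 comes from 5-hydroxyvanillin.
- Ring order: temporary lactol ring (step 3), then opened and replaced by the dioxane ring of the target (step 5).

Key step: step 5

Remark: lactol 7 is used as its racemic hemiacetal. It is the ring tautomer of hydroxy aldehyde 6 and is taken to enter step 5 by amine exchange at its hemiacetal carbon, where that stereocentre is destroyed, so it has no bearing on the outcome.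
Remark: the cinchona-derived primary amine in step 5 is chosen to be the pseudo-enantiomer that leads to the 3R series.

Step 1
Reactants: 1 5-bromo-2-hydroxy-3-methoxybenzaldehyde; 2 2-bromo-1,1-diethoxyethane
Product: 3 5-bromo-2-(2,2-diethoxyethoxy)-3-methoxybenzaldehyde
Conditions: K2CO3, KI (cat.), DMF, 110 °C
Reagents that add atoms: none
Why: Williamson ether synthesis on the only phenol of 1 places the two-carbon unit unambiguously on the oxygen flanked by OMe; the hindered phenoxide and the sluggish bromoacetal need a polar aprotic solvent and heat, and the product has no acidic C–H that could condense with the ortho aldehyde.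

Step 2
Reactants: 3 5-bromo-2-(2,2-diethoxyethoxy)-3-methoxybenzaldehyde
Product: 5 5-bromo-2-(2,2-diethoxyethoxy)-3-methoxyphenol, via aryl formate 4 (not isolated)
Conditions: mCPBA (acid-free, dried), CH2Cl2, 0 °C to rt; then Et3N (cat.), MeOH, rt
Reagents that add atoms: mCPBA (3-chloroperoxybenzoic acid), OOC(=O)c1cccc(Cl)c1
Why: Baeyer–Villiger oxidation of an ortho-alkoxybenzaldehyde should proceed by aryl migration to formate 4, which mild methanolysis cleaves to the phenol; the dry, acid-free medium should spare the diethyl acetal.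

Step 3
Reactants: 5 5-bromo-2-(2,2-diethoxyethoxy)-3-methoxyphenol
Product: 7 7-bromo-5-methoxy-2,3-dihydro-1,4-benzodioxin-2-ol (lactol), via open-chain aldehyde 6 (not isolated)
Conditions: HCl (1 M aq., cat.), THF, rt
Reagents that add atoms: water, O
Why: Acid-catalysed acetal hydrolysis releases aldehyde 6, which the ortho phenol should trap at once as the six-membered cyclic hemiacetal, a storable form that does not self-condense.

Step 4
Reactants: 8 3,4-dihydroxy-5-methoxybenzaldehyde
Product: 9 3-methoxy-4,5-bis(methoxymethoxy)benzaldehyde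
Conditions: MOMCl, K2CO3, acetone, 0 °C to rt
Reagents that add atoms: chloromethyl methyl ether (MOMCl), COCCl
Why: O-Alkylation of both phenols (MOM ether formation) gives acetals that tolerate amines, hydride, aqueous carbonate and palladium and are removed by acid at the end.

Step 5
Reactants: 7 7-bromo-5-methoxy-2,3-dihydro-1,4-benzodioxin-2-ol; 9 3-methoxy-4,5-bis(methoxymethoxy)benzaldehyde
Product: 12 [(2R,3R)-6-bromo-8-methoxy-3-[3-methoxy-4,5-bis(methoxymethoxy)phenyl]-2,3-dihydro-1,4-benzodioxin-2-yl]methanol, via aryloxy enal 10 (not isolated), via benzodioxine carbaldehyde 11 (not isolated)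
Conditions: 9-amino-9-deoxy-epi-quinine or 9-amino-9-deoxy-epi-quinidine (20 mol %, the pseudo-enantiomer giving 12), CF3CO2H (30 mol %), toluene, 40 °C; then MeOH, NaBH4, −20 °C
Reagents that add atoms: none
Why: Proposed new method: the primary amine condenses at the hemiacetal carbon of lactol 7 (N,O-acetal, ring-opened iminium ion, then enamine, which frees the phenol), the enamine condenses (Mannich/aldol addition, then loss of water) with the non-enolisable aldehyde 9 to the iminium ion of (Z)-enal 10, in which the benzylic carbon is the β-carbon and the free phenol on the α-aryloxy group adds to it; tautomerisation and hydrolysis give aldehyde 11, which NaBH4 reduces in the same flask. The closest known reaction types are the Kabbe chromanone synthesis (amine-mediated aldol condensation followed by intramolecular oxa-Michael closure), amine-catalysed cross-aldol condensation to α-substituted cinnamaldehydes, and iminium catalysis of hetero-Michael additions to α-branched enals by cinchona-derived primary amines. The dioxane ring closes by a 6-endo-trig oxa-Michael addition that forms the bond from the phenol oxygen O4 to the aryl-bearing carbon C3. C3 is set by the catalyst, which should shield one face of the iminium ion so that the phenol, activated by the quinuclidine base, reaches the Re face of the β-carbon (3R); the formyl-bearing C2 is α to the iminium/enamine and should equilibrate to the trans, diequatorial aldehyde before hydride fixes it. The step needs cross- rather than self-condensation and a single mode of closure: 9 cannot enolise and is used in slight excess while the enolisable partner is stored as lactol 7, and the only free phenol sits ortho to the aryloxy oxygen, so only the six-membered ring can form. Reduction at low temperature directly after closure should forestall retro-oxa-Michael opening, the process that would erode enantiomeric purity.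

Step 6
Reactants: 12 [(2R,3R)-6-bromo-8-methoxy-3-[3-methoxy-4,5-bis(methoxymethoxy)phenyl]-2,3-dihydro-1,4-benzodioxin-2-yl]methanol; 13 2-[(1E)-3,3-diethoxyprop-1-en-1-yl]-4,4,5,5-tetramethyl-1,3,2-dioxaborolane
Product: 14 [(2R,3R)-6-[(1E)-3,3-diethoxyprop-1-en-1-yl]-8-methoxy-3-[3-methoxy-4,5-bis(methoxymethoxy)phenyl]-2,3-dihydro-1,4-benzodioxin-2-yl]methanol
Conditions: Pd(dppf)Cl2 (5 mol %), K2CO3 (2 M aq.), 1,4-dioxane, 80 °C
Reagents that add atoms: none
Why: Suzuki–Miyaura coupling of the unhindered aryl bromide with the (E)-alkenylboronate should transfer the three-carbon unit with retention of alkene geometry; the free primary alcohol, the MOM ethers and the acetal tolerate aqueous carbonate, and neither stereocentre is touched.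

Step 7
Reactants: 14 [(2R,3R)-6-[(1E)-3,3-diethoxyprop-1-en-1-yl]-8-methoxy-3-[3-methoxy-4,5-bis(methoxymethoxy)phenyl]-2,3-dihydro-1,4-benzodioxin-2-yl]methanol
Product: 16 (2E)-3-[(2R,3R)-3-(3,4-dihydroxy-5-methoxyphenyl)-2-(hydroxymethyl)-8-methoxy-2,3-dihydro-1,4-benzodioxin-6-yl]prop-2-enal, via MOM-protected enal 15 (not isolated)
Conditions: HCl (3 M aq.), THF, 45 °C, argon
Reagents that add atoms: water, O
Why: Acid-catalysed hydrolysis should cleave the diethyl acetal first (giving the thermodynamic E-enal 15) and then the two aryl MOM acetals; the trans-benzodioxane is the more stable diastereomer and should survive dilute acid at this temperature.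

**Compound list**
1 | 5-bromo-2-hydroxy-3-methoxybenzaldehyde | COc1cc(Br)cc(C=O)c1O | starting material
2 | 2-bromo-1,1-diethoxyethane | CCOC(CBr)OCC | starting material
3 | 5-bromo-2-(2,2-diethoxyethoxy)-3-methoxybenzaldehyde | CCOC(COc1c(C=O)cc(Br)cc1OC)OCC | intermediate
4 | 5-bromo-2-(2,2-diethoxyethoxy)-3-methoxyphenyl formate | CCOC(COc1c(OC=O)cc(Br)cc1OC)OCC | intermediate
5 | 5-bromo-2-(2,2-diethoxyethoxy)-3-methoxyphenol | CCOC(COc1c(O)cc(Br)cc1OC)OCC | intermediate
6 | 2-(4-bromo-2-hydroxy-6-methoxyphenoxy)acetaldehyde | O=CCOc1c(O)cc(Br)cc1OC | intermediate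
7 | 7-bromo-5-methoxy-2,3-dihydro-1,4-benzodioxin-2-ol (racemic lactol) | COc1cc(Br)cc2OC(O)COc12 | intermediate
8 | 3,4-dihydroxy-5-methoxybenzaldehyde | COc1cc(C=O)cc(O)c1O | starting material
9 | 3-methoxy-4,5-bis(methoxymethoxy)benzaldehyde | COCOc1cc(C=O)cc(OC)c1OCOC | intermediate
10 | (2Z)-2-(4-bromo-2-hydroxy-6-methoxyphenoxy)-3-[3-methoxy-4,5-bis(methoxymethoxy)phenyl]prop-2-enal (present as its iminium ion) | O=C/C(Oc1c(O)cc(Br)cc1OC)=C/c1cc(OC)c(OCOC)c(OCOC)c1 | intermediate
11 | (2S,3R)-6-bromo-8-methoxy-3-[3-methoxy-4,5-bis(methoxymethoxy)phenyl]-2,3-dihydro-1,4-benzodioxine-2-carbaldehyde | COc1cc([C@H]2Oc3cc(Br)cc(OC)c3O[C@@H]2C=O)cc(OCOC)c1OCOC | intermediate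
12 | [(2R,3R)-6-bromo-8-methoxy-3-[3-methoxy-4,5-bis(methoxymethoxy)phenyl]-2,3-dihydro-1,4-benzodioxin-2-yl]methanol | COc1cc([C@H]2Oc3cc(Br)cc(OC)c3O[C@@H]2CO)cc(OCOC)c1OCOC | intermediate
13 | 2-[(1E)-3,3-diethoxyprop-1-en-1-yl]-4,4,5,5-tetramethyl-1,3,2-dioxaborolane | CCOC(OCC)/C=C/B1OC(C)(C)C(C)(C)O1 | starting material
14 | [(2R,3R)-6-[(1E)-3,3-diethoxyprop-1-en-1-yl]-8-methoxy-3-[3-methoxy-4,5-bis(methoxymethoxy)phenyl]-2,3-dihydro-1,4-benzodioxin-2-yl]methanol | COc1cc([C@H]2Oc3cc(/C=C/C(OCC)OCC)cc(OC)c3O[C@@H]2CO)cc(OCOC)c1OCOC | intermediate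
15 | (2E)-3-[(2R,3R)-2-(hydroxymethyl)-8-methoxy-3-[3-methoxy-4,5-bis(methoxymethoxy)phenyl]-2,3-dihydro-1,4-benzodioxin-6-yl]prop-2-enal | COc1cc([C@H]2Oc3cc(/C=C/C=O)cc(OC)c3O[C@@H]2CO)cc(OCOC)c1OCOC | intermediate
16 | (2E)-3-[(2R,3R)-3-(3,4-dihydroxy-5-methoxyphenyl)-2-(hydroxymethyl)-8-methoxy-2,3-dihydro-1,4-benzodioxin-6-yl]prop-2-enal | COc1cc([C@H]2Oc3cc(/C=C/C=O)cc(OC)c3O[C@@H]2CO)cc(O)c1O | target

**Step count and risks**
Total step count: 7. Longest linear sequence: 6 steps (steps 1, 2, 3, 5, 6, 7, from compound 1).

Steps most likely to fail: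

1. Step 5 (bears the label). What may go wrong: poor facial discrimination at the α-branched iminium ion, reversible ring opening (retro-oxa-Michael) before the hydride arrives, or self-condensation of the enamine derived from 7 outrunning the cross-condensation. The fallback uses known chemistry, sets out from lactol 7 and comes back at 12. Lactol 7 is oxidised with Ag2CO3 on Celite (toluene, reflux) to 7-bromo-5-methoxy-1,4-benzodioxin-2(3H)-one F1. The aryl lactone is opened with the lithium salt of (S)-4-benzyl-1,3-oxazolidin-2-one (nBuLi, THF, −78 °C) and the liberated phenoxide is capped with Ac2O, giving (4S)-3-{[2-(acetyloxy)-4-bromo-6-methoxyphenoxy]acetyl}-4-benzyl-1,3-oxazolidin-2-one F2. An Evans syn-aldol reaction (Bu2BOTf, iPr2NEt, CH2Cl2, −78 to 0 °C) with aldehyde 9 should give (4S)-3-[(2S,3R)-2-[2-(acetyloxy)-4-bromo-6-methoxyphenoxy]-3-hydroxy-3-[3-methoxy-4,5-bis(methoxymethoxy)phenyl]propanoyl]-4-benzyl-1,3-oxazolidin-2-one F3, in which the auxiliary fixes the aryloxy-bearing carbon. LiBH4 (THF, MeOH, 0 °C) removes the auxiliary reductively and cleaves the aryl acetate, giving (1R,2R)-2-(4-bromo-2-hydroxy-6-methoxyphenoxy)-1-[3-methoxy-4,5-bis(methoxymethoxy)phenyl]propane-1,3-diol F4. A sulfonic acid resin (Amberlyst 15, dry CH2Cl2, rt, short contact time) ionises the electron-rich benzylic alcohol and the ortho phenol captures the cation; the fixed neighbouring centre should direct the aryl group trans, giving 12.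

2. Step 7. What may go wrong: the aryl MOM acetals cleave more slowly than the diethyl acetal, so the freed enal and the electron-rich catechol are exposed for a long time to acid and to released formaldehyde (hydroxymethylation, conjugate addition, oligomerisation), and prolonged acid could ionise the benzylic C3–O4 bond and epimerise C3. The fallback separates the two unmaskings; it sets out from 12 and comes back at 16. The MOM ethers are removed on the bromide, where no enal is present (HCl 3 M aq., THF, 45 °C), giving 5-[(2R,3R)-7-bromo-3-(hydroxymethyl)-5-methoxy-2,3-dihydro-1,4-benzodioxin-2-yl]-3-methoxybenzene-1,2-diol F5. Suzuki–Miyaura coupling with 13 as in step 6, under rigorous exclusion of oxygen, gives 5-[(2R,3R)-7-[(1E)-3,3-diethoxyprop-1-en-1-yl]-3-(hydroxymethyl)-5-methoxy-2,3-dihydro-1,4-benzodioxin-2-yl]-3-methoxybenzene-1,2-diol F6. The acetal alone is then hydrolysed under very mild conditions (pyridinium tosylate, acetone–water, rt) to 16.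

3. Step 6. What may go wrong: protodeboronation of 13, or hydrolytic loss of its acetal, in hot aqueous base before transmetalation, leaving 12 unconverted. The fallback replaces the boron reagent by an alkene insertion; it sets out from 12 and comes back at 14. A Mizoroki–Heck reaction of 12 with acrolein diethyl acetal (3,3-diethoxyprop-1-ene; Pd(OAc)2, nBu4NOAc, K2CO3, KCl, DMF, 90 °C), in which β-hydride elimination toward the ring gives the cinnamyl acetal, should give 14 directly; no new compound is made.

Further compounds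
F1 | step 5 | 7-bromo-5-methoxy-1,4-benzodioxin-2(3H)-one | COc1cc(Br)cc2OC(=O)COc12
F2 | step 5 | (4S)-3-{[2-(acetyloxy)-4-bromo-6-methoxyphenoxy]acetyl}-4-benzyl-1,3-oxazolidin-2-one | CC(=O)Oc1cc(Br)cc(OC)c1OCC(=O)N1[C@@H](Cc2ccccc2)COC1=O
F3 | step 5 | (4S)-3-[(2S,3R)-2-[2-(acetyloxy)-4-bromo-6-methoxyphenoxy]-3-hydroxy-3-[3-methoxy-4,5-bis(methoxymethoxy)phenyl]propanoyl]-4-benzyl-1,3-oxazolidin-2-one | COc1cc([C@@H](O)[C@H](Oc2c(OC(C)=O)cc(Br)cc2OC)C(=O)N2[C@@H](Cc3ccccc3)COC2=O)cc(OCOC)c1OCOC
F4 | step 5 | (1R,2R)-2-(4-bromo-2-hydroxy-6-methoxyphenoxy)-1-[3-methoxy-4,5-bis(methoxymethoxy)phenyl]propane-1,3-diol | COc1cc([C@@H](O)[C@H](Oc2c(O)cc(Br)cc2OC)CO)cc(OCOC)c1OCOC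
F0 | step 6 | none | none
F5 | step 7 | 5-[(2R,3R)-7-bromo-3-(hydroxymethyl)-5-methoxy-2,3-dihydro-1,4-benzodioxin-2-yl]-3-methoxybenzene-1,2-diol | COc1cc([C@H]2Oc3cc(Br)cc(OC)c3O[C@@H]2CO)cc(O)c1O
F6 | step 7 | 5-[(2R,3R)-7-[(1E)-3,3-diethoxyprop-1-en-1-yl]-3-(hydroxymethyl)-5-methoxy-2,3-dihydro-1,4-benzodioxin-2-yl]-3-methoxybenzene-1,2-diol | COc1cc([C@H]2Oc3cc(/C=C/C(OCC)OCC)cc(OC)c3O[C@@H]2CO)cc(O)c1O
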